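Everything rests on unzipping rings A and B at C4–C5 and C10–C9. C3–O, the quaternary C4 with equatorial C18H2OH, C5, C10, C9 and the C8=C17 methylene are the fingerprint of an all-E farnesyl chain capped by an (E)-hydroxymethyl epoxide. One titanocene radical cascade on that acyclic precursor, a (3R,4R)-epoxy diene silyl ether whose tail is a 3-furyl group, closes both rings, sets C4, C5, C9 and C10 and leaves the exocyclic alkene. The furan is a ring foreign to the target: it stores the 13Z C15/C16 enediol and is opened by oxidation and reduction afterwards, before the angelate is put on C3–OH.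

Key step: step 11

Remark on the chemistry: labdane numbering is used from compound 12 onward (farnesyl C12 becomes C18, farnesyl C1 becomes C11), and commercial farnesol is taken to be the isomerically pure (2E,6E) compound.

Step 1
Reactants: 1 (2E,6E)-farnesol
Product: 2 (2E,6E)-farnesyl acetate
Conditions: Ac2O, pyridine, DMAP (cat.), CH2Cl2, 0 °C to rt
Reagents that add atoms: acetic anhydride, CC(=O)OC(C)=O
Why: Plain O-acylation of the primary allylic alcohol masks the future C11 oxygen and deactivates the neighbouring alkene toward the allylic oxidation that follows.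

Step 2
Reactants: 2 (2E,6E)-farnesyl acetate
Product: 3 (2E,6E,10E)-12-hydroxyfarnesyl acetate
Conditions: SeO2 (cat.), salicylic acid (cat.), t-BuOOH, CH2Cl2, 0 °C to rt, stopped at partial conversion
Reagents that add atoms: tert-butyl hydroperoxide, CC(C)(C)OO
Why: Catalytic selenium dioxide allylic oxidation (Riley type, ene reaction then [2,3]-shift) should hydroxylate the terminal, most electron-rich trisubstituted alkene at its E-methyl group, giving the (E)-allylic alcohol that becomes C18.

Step 3
Reactants: 3 (2E,6E,10E)-12-hydroxyfarnesyl acetate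
Product: 4 (2E,6E,10E)-12-(tert-butyldimethylsilyloxy)farnesyl acetate
Conditions: TBSCl, imidazole, DMF, 0 °C to rt
Reagents that add atoms: tert-butyldimethylsilyl chloride, CC(C)(C)[Si](C)(C)Cl
Why: Imidazole-promoted silylation of the primary allylic alcohol gives an ether that should survive methanolysis, bromide formation and the Grignard coupling.

Step 4
Reactants: 4 (2E,6E,10E)-12-(tert-butyldimethylsilyloxy)farnesyl acetate
Product: 5 (2E,6E,10E)-12-(tert-butyldimethylsilyloxy)farnesol
Conditions: K2CO3 (cat.), MeOH, 0 °C to rt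
Reagents that add atoms: none
Why: Base-catalysed transesterification removes the acetate as methyl acetate under conditions too mild to touch the silyl ether.

Step 5
Reactants: 5 (2E,6E,10E)-12-(tert-butyldimethylsilyloxy)farnesol
Product: 7 (2E,6E,10E)-12-(tert-butyldimethylsilyloxy)farnesyl bromide, via allylic mesylate 6 (not isolated)
Conditions: MsCl, Et3N, THF, −40 °C; then LiBr, THF, −40 to 0 °C
Reagents that add atoms: lithium bromide, [Li+].[Br-]
Why: Mesylation followed by SN2 displacement with bromide in the same flask is a non-acidic entry to the primary allylic bromide and should keep the E alkene and the silyl ether intact.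

Step 6
Reactants: 8 3-furanmethanol
Product: 10 3-(chloromethyl)furan, via furan-3-ylmethyl mesylate 9 (not isolated)
Conditions: MsCl, LiCl, 2,4,6-collidine, DMF, 0 °C; cold work-up, used at once
Reagents that add atoms: lithium chloride, [Li+].[Cl-]
Why: Buffered mesylation with chloride displacement in the same flask avoids the acid that would degrade the furan, and the chloride is made fresh because it stores poorly.

Step 7
Reactants: 10 3-(chloromethyl)furan; 7 (2E,6E,10E)-12-(tert-butyldimethylsilyloxy)farnesyl bromide
Product: 12 3-[(3E,7E,11E)-13-(tert-butyldimethylsilyloxy)-4,8,12-trimethyltrideca-3,7,11-trien-1-yl]furan, via (furan-3-ylmethyl)magnesium chloride 11 (not isolated)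
Conditions: 10, Mg turnings, THF, 0 °C to rt (dilute, slow addition); then 7, Li2CuCl4 (cat.), THF, −10 to 0 °C
Reagents that add atoms: none
Why: Li2CuCl4-catalysed coupling of a benzylic-type Grignard reagent with a primary allylic bromide should take place at the α-carbon with the E alkene kept, forming C11–C12 and completing the C20 chain.

Step 8
Reactants: 12 3-[(3E,7E,11E)-13-(tert-butyldimethylsilyloxy)-4,8,12-trimethyltrideca-3,7,11-trien-1-yl]furan
Product: 13 (2E,6E,10E)-13-(furan-3-yl)-2,6,10-trimethyltrideca-2,6,10-trien-1-ol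
Conditions: TBAF, THF, 0 °C to rt
Reagents that add atoms: none
Why: Fluoride desilylation under neutral conditions, which the acid-sensitive furan tolerates, frees the (E)-allylic alcohol that must direct the epoxidation.

Step 9
Reactants: 13 (2E,6E,10E)-13-(furan-3-yl)-2,6,10-trimethyltrideca-2,6,10-trien-1-ol
Product: 14 [(2R,3R)-3-[(3E,7E)-10-(furan-3-yl)-3,7-dimethyldeca-3,7-dien-1-yl]-2-methyloxiran-2-yl]methanol
Conditions: Ti(OiPr)4 (cat.), D-(−)-diethyl tartrate, anhydrous t-BuOOH, 4 Å molecular sieves, CH2Cl2, −20 °C
Reagents that add atoms: tert-butyl hydroperoxide, CC(C)(C)OO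
Why: Sharpless asymmetric epoxidation is hydroxyl-directed, so only the C3=C4 alkene reacts, and for an (E)-2-methyl allylic alcohol the D-(−)-tartrate ligand should give the (3R,4R)-epoxide (labdane numbering); the remote 3-alkylfuran is not a furyl carbinol and offers the titanium peroxide no handle.

Step 10
Reactants: 14 [(2R,3R)-3-[(3E,7E)-10-(furan-3-yl)-3,7-dimethyldeca-3,7-dien-1-yl]-2-methyloxiran-2-yl]methanol
Product: 15 (2R,3R)-epoxy alcohol tert-butyldimethylsilyl ether (cyclisation precursor)
Conditions: TBSCl, imidazole, CH2Cl2, 0 °C to rt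
Reagents that add atoms: tert-butyldimethylsilyl chloride, CC(C)(C)[Si](C)(C)Cl
Why: Silylation caps the C18 hydroxyl so that it cannot bind titanium or be lost in the radical step, and it supplies the bulk that biases C4.

Step 11
Reactants: 15 (2R,3R)-epoxy alcohol tert-butyldimethylsilyl ether (cyclisation precursor)
Product: 16 (3R,4S,5S,9R,10S)-18-(tert-butyldimethylsilyloxy)-15,16-epoxylabda-8(17),13(16),14-trien-3-ol
Conditions: Cp2TiCl2 (2.2 equiv), Mn dust (8 equiv), rigorously degassed THF, rt, 15 added slowly in dilute solution; aq. NaH2PO4 quench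
Reagents that add atoms: none
Why: Cp2TiCl (trivalent titanium, formed from Cp2TiCl2 and Mn) gives one electron to the epoxide and cleaves C4–O to a tertiary C4 radical with the C3–O–Ti bond kept; the cascade then forms C4–C5 and C10–C9, and the tertiary C8 radical is taken up by a second Cp2TiCl and loses a C17 hydrogen to leave the C8=C17 methylene. The reaction type is the titanocene-mediated radical epoxypolyene cyclisation, established for epoxyfarnesyl-type chains that end in an exocyclic alkene. Ring A closes by 6-endo-trig addition of the C4 radical to C5 of the C5=C10 alkene and ring B by 6-endo-trig addition of the C10 radical to C9 of the C9=C8 alkene, each through a chair. C3 is inherited from the epoxide because its C–O bond is never broken; C5, C10 and C9 follow from chair–chair folding of the all-E chain with the bulky C3–O–Ti group equatorial, which gives the trans-decalin with the C9 side chain equatorial; C4 is set by the planar radical reacting in the chair that keeps the larger CH2OSi group equatorial and out of a 1,3-diaxial contact with the C10 methyl. The step needs three selectivities: this chair–chair diastereoselection, exocyclic rather than endocyclic alkene formation (hydrogen loss from the least hindered C17 methyl at the titanium-bound stage), and no reaction at the furan, which the radical manifold secures because a C8 cation would be captured by furan C2 as a third ring whereas the nucleophilic tertiary C8 radical would have to build a congested quaternary centre with loss of aromaticity. No Lewis acid is present, the C18 silyloxy group is not a radical leaving group, and slow addition in dilute THF should let cyclisation of the tertiary C4 radical outrun its reduction.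

Step 12
Reactants: 16 (3R,4S,5S,9R,10S)-18-(tert-butyldimethylsilyloxy)-15,16-epoxylabda-8(17),13(16),14-trien-3-ol
Product: 19 (3R,4S,5S,9R,10S)-18-(tert-butyldimethylsilyloxy)-3-hydroxylabda-8(17),13-dien-15,16-olide, via furan endoperoxide 17 (not isolated), via γ-hydroxybutenolide 18 (not isolated)
Conditions: O2, visible light, tetraphenylporphyrin (cat.), i-Pr2NEt, CH2Cl2, −78 °C; argon purge; then NaBH4, MeOH, −78 to 0 °C; aq. citric acid work-up
Reagents that add atoms: dioxygen, O=O
Why: Singlet oxygen should add [4+2] across C15/C16 of the electron-rich furan far faster than it engages the 1,1-disubstituted C8=C17 alkene in an ene reaction, the hindered amine fragments endoperoxide 17 (Kornblum–DeLaMare type) to γ-hydroxybutenolide 18, and borohydride reduction of its masked C16 aldehyde with relactonisation on work-up should give butenolide 19; any regioisomeric butenolide would be taken to the same diol in the next step.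

Step 13
Reactants: 19 (3R,4S,5S,9R,10S)-18-(tert-butyldimethylsilyloxy)-3-hydroxylabda-8(17),13-dien-15,16-olide
Product: 20 (3R,4S,5S,9R,10S,13Z)-18-(tert-butyldimethylsilyloxy)labda-8(17),13-diene-3,15,16-triol
Conditions: i-Bu2AlH (5 equiv), CH2Cl2, −78 to 0 °C; aq. KNaC4H4O6 (potassium sodium tartrate) work-up
Reagents that add atoms: none
Why: 1,2-Reduction of the unsaturated lactone by the aluminium hydride, with excess reagent and warming to carry the lactol stage through to the alcohol, should give the diol with the 13Z geometry fixed by the ring it came from; the silyl ether and the 8(17)-alkene are inert.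

Step 14
Reactants: 20 (3R,4S,5S,9R,10S,13Z)-18-(tert-butyldimethylsilyloxy)labda-8(17),13-diene-3,15,16-triol
Product: 21 (3R,4S,5S,9R,10S,13Z)-15,16,18-tris(tert-butyldimethylsilyloxy)labda-8(17),13-dien-3-ol
Conditions: TBSCl (2.3 equiv), imidazole, CH2Cl2, 0 °C
Reagents that add atoms: tert-butyldimethylsilyl chloride, CC(C)(C)[Si](C)(C)Cl
Why: Rate-selective silylation should take the two primary allylic hydroxyls and leave the secondary C3 hydroxyl, which is flanked by the quaternary C4, free for acylation.

Step 15
Reactants: 21 (3R,4S,5S,9R,10S,13Z)-15,16,18-tris(tert-butyldimethylsilyloxy)labda-8(17),13-dien-3-ol; 22 angelic acid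
Product: 24 (3R,4S,5S,9R,10S,13Z)-15,16,18-tris(tert-butyldimethylsilyloxy)labda-8(17),13-dien-3-yl (Z)-2-methylbut-2-enoate, via mixed anhydride 23 (not isolated)
Conditions: 22, 2,4,6-trichlorobenzoyl chloride, Et3N, toluene, rt; then 21, toluene, 75–80 °C, no DMAP, stopped as soon as 21 is consumed
Reagents that add atoms: none
Why: In this Yamaguchi-type esterification the alcohol attacks the unshielded angeloyl carbonyl of the mixed anhydride, and leaving out the nucleophilic catalyst removes the reversible conjugate addition that would isomerise the angelate to the tiglate.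

Step 16
Reactants: 24 (3R,4S,5S,9R,10S,13Z)-15,16,18-tris(tert-butyldimethylsilyloxy)labda-8(17),13-dien-3-yl (Z)-2-methylbut-2-enoate
Product: 25 (3R,4S,5S,9R,10S,13Z)-15,16,18-trihydroxylabda-8(17),13-dien-3-yl (Z)-2-methylbut-2-enoate (target CNP0237954.1)
Conditions: HF·pyridine, pyridine, THF, 0 °C to rt
Reagents that add atoms: none
Why: Buffered acidic fluoride desilylation should remove all three silyl ethers without the basic alkoxide conditions that promote 3-O to 18-O acyl migration or angelate isomerisation.

Compound list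

1 | (2E,6E)-farnesol | CC(C)=CCC/C(C)=C/CC/C(C)=C/CO | starting material
2 | (2E,6E)-farnesyl acetate | CC(C)=CCC/C(C)=C/CC/C(C)=C/COC(C)=O | intermediate
3 | (2E,6E,10E)-12-hydroxyfarnesyl acetate | OC/C(C)=C/CC/C(C)=C/CC/C(C)=C/COC(C)=O | intermediate
4 | (2E,6E,10E)-12-(tert-butyldimethylsilyloxy)farnesyl acetate | CC(C)(C)[Si](C)(C)OC/C(C)=C/CC/C(C)=C/CC/C(C)=C/COC(C)=O | intermediate
5 | (2E,6E,10E)-12-(tert-butyldimethylsilyloxy)farnesol | CC(C)(C)[Si](C)(C)OC/C(C)=C/CC/C(C)=C/CC/C(C)=C/CO | intermediate
6 | (2E,6E,10E)-12-(tert-butyldimethylsilyloxy)farnesyl methanesulfonate | CC(C)(C)[Si](C)(C)OC/C(C)=C/CC/C(C)=C/CC/C(C)=C/COS(C)(=O)=O | intermediate (not isolated)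
7 | (2E,6E,10E)-12-(tert-butyldimethylsilyloxy)farnesyl bromide | CC(C)(C)[Si](C)(C)OC/C(C)=C/CC/C(C)=C/CC/C(C)=C/CBr | intermediate
8 | 3-furanmethanol | OCc1ccoc1 | starting material
9 | furan-3-ylmethyl methanesulfonate | CS(=O)(=O)OCc1ccoc1 | intermediate (not isolated)
10 | 3-(chloromethyl)furan | ClCc1ccoc1 | intermediate
11 | (furan-3-ylmethyl)magnesium chloride | Cl[Mg]Cc1ccoc1 | intermediate (not isolated)
12 | 3-[(3E,7E,11E)-13-(tert-butyldimethylsilyloxy)-4,8,12-trimethyltrideca-3,7,11-trien-1-yl]furan | CC(C)(C)[Si](C)(C)OC/C(C)=C/CC/C(C)=C/CC/C(C)=C/CCc1ccoc1 | intermediate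
13 | (2E,6E,10E)-13-(furan-3-yl)-2,6,10-trimethyltrideca-2,6,10-trien-1-ol | OC/C(C)=C/CC/C(C)=C/CC/C(C)=C/CCc1ccoc1 | intermediate
14 | [(2R,3R)-3-[(3E,7E)-10-(furan-3-yl)-3,7-dimethyldeca-3,7-dien-1-yl]-2-methyloxiran-2-yl]methanol, the (3R,4R)-epoxide in labdane numbering | OC[C@@]1(C)O[C@@H]1CC/C(C)=C/CC/C(C)=C/CCc1ccoc1 | intermediate
15 | tert-butyldimethylsilyl ether of 14 at the C18 oxygen, (2R,3R)-epoxide | CC(C)(C)[Si](C)(C)OC[C@@]1(C)O[C@@H]1CC/C(C)=C/CC/C(C)=C/CCc1ccoc1 | intermediate
16 | (3R,4S,5S,9R,10S)-18-(tert-butyldimethylsilyloxy)-15,16-epoxylabda-8(17),13(16),14-trien-3-ol (ent-labdane series, trans-decalin, equatorial 3-OH and C18, furan intact) | C=C1CC[C@H]2[C@@](C)(CC[C@@H](O)[C@]2(C)CO[Si](C)(C)C(C)(C)C)[C@@H]1CCc1ccoc1 | intermediate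
17 | furan endoperoxide of 16 (2,3,7-trioxabicyclo[2.2.1]hept-5-ene on C13–C16, bridgehead diastereomers) | C=C1CC[C@H]2[C@@](C)(CC[C@@H](O)[C@]2(C)CO[Si](C)(C)C(C)(C)C)[C@@H]1CCC1=CC2OOC1O2 | intermediate (not isolated)
18 | (3R,4S,5S,9R,10S)-18-(tert-butyldimethylsilyloxy)-3,16-dihydroxylabda-8(17),13-dien-15,16-olide (γ-hydroxybutenolide, C16 epimers) | C=C1CC[C@H]2[C@@](C)(CC[C@@H](O)[C@]2(C)CO[Si](C)(C)C(C)(C)C)[C@@H]1CCC1=CC(=O)OC1O | intermediate (not isolated)
19 | (3R,4S,5S,9R,10S)-18-(tert-butyldimethylsilyloxy)-3-hydroxylabda-8(17),13-dien-15,16-olide | C=C1CC[C@H]2[C@@](C)(CC[C@@H](O)[C@]2(C)CO[Si](C)(C)C(C)(C)C)[C@@H]1CCC1=CC(=O)OC1 | intermediate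
20 | (3R,4S,5S,9R,10S,13Z)-18-(tert-butyldimethylsilyloxy)labda-8(17),13-diene-3,15,16-triol | C=C1CC[C@H]2[C@@](C)(CC[C@@H](O)[C@]2(C)CO[Si](C)(C)C(C)(C)C)[C@@H]1CC/C(=C/CO)CO | intermediate
21 | (3R,4S,5S,9R,10S,13Z)-15,16,18-tris(tert-butyldimethylsilyloxy)labda-8(17),13-dien-3-ol | C=C1CC[C@H]2[C@@](C)(CC[C@@H](O)[C@]2(C)CO[Si](C)(C)C(C)(C)C)[C@@H]1CC/C(=C/CO[Si](C)(C)C(C)(C)C)CO[Si](C)(C)C(C)(C)C | intermediate
22 | angelic acid, (Z)-2-methylbut-2-enoic acid | C/C=C(/C)C(=O)O | starting material
23 | (Z)-2-methylbut-2-enoic 2,4,6-trichlorobenzoic anhydride | C/C=C(/C)C(=O)OC(=O)c1c(Cl)cc(Cl)cc1Cl | intermediate (not isolated)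
24 | (3R,4S,5S,9R,10S,13Z)-15,16,18-tris(tert-butyldimethylsilyloxy)labda-8(17),13-dien-3-yl (Z)-2-methylbut-2-enoate | C=C1CC[C@H]2[C@@](C)(CC[C@@H](OC(=O)/C(C)=C\C)[C@]2(C)CO[Si](C)(C)C(C)(C)C)[C@@H]1CC/C(=C/CO[Si](C)(C)C(C)(C)C)CO[Si](C)(C)C(C)(C)C | intermediate
25 | (3R,4S,5S,9R,10S,13Z)-15,16,18-trihydroxylabda-8(17),13-dien-3-yl (Z)-2-methylbut-2-enoate, CNP0237954.1 | C=C1CC[C@H]2[C@@](C)(CC[C@@H](OC(=O)/C(C)=C\C)[C@]2(C)CO)[C@@H]1CC/C(=C/CO)CO | target

Total step count: 16. Longest linear sequence: 15 steps (steps 1–5 and 7–16, from farnesol); step 6 is the one-step side branch.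

Steps most likely to fail

Step 11. The processes at risk are interception of the C8 radical by the furan, interruption of the cascade after ring A, and reduction of the C4 radical before it cyclises. The fallback runs the bicyclisation before the heteroarene is in the molecule. Setting out from hydroxy acetate 3, Sharpless epoxidation with D-(−)-diethyl tartrate would give epoxy alcohol acetate F1. Silylation (TBSCl, imidazole) would give epoxy silyl ether acetate F2. The same Cp2TiCl cascade would give bicyclic hydroxy acetate F3, now on the plain epoxyfarnesyl acetate type of substrate for which this cyclisation is best documented. Methanolysis (K2CO3, MeOH) would give bicyclic diol F4, and selective iodination of the primary C11 hydroxyl (I2, PPh3, imidazole) would give bicyclic iodide F5. Li2CuCl4-catalysed alkyl–alkyl coupling with an excess of Grignard reagent 11 (one equivalent is consumed by the C3 hydroxyl) would form C11–C12 and come back to the route at 16.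

Step 15. The processes at risk are Z-to-E isomerisation of the activated acyl group at the temperature the hindered C3 hydroxyl demands, and slow acylation. The fallback builds the angelate on the molecule instead of transferring it. Setting out from alcohol 21, carbodiimide esterification (DCC, DMAP, CH2Cl2) with 2-[bis(2,2,2-trifluoroethoxy)phosphoryl]propanoic acid would give phosphonopropionate ester F6. Still–Gennari olefination (KN(SiMe3)2, 18-crown-6, THF, −78 °C, then acetaldehyde) would then form the Z-trisubstituted enoate and come back to the route at 24.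

Step 7. The processes at risk are Wurtz-type homocoupling while the Grignard reagent forms, bond formation through a ring carbon of the furylmethyl nucleophile, and attack at the γ-carbon of the allyl bromide with loss of the E alkene. The fallback reverses the polarity. Setting out from bromide 7, displacement with PhSO2Na (DMF) would give allylic phenyl sulfone F7. Deprotonation (n-BuLi, THF, −78 °C) and alkylation with chloride 10 would give furylmethylated sulfone F8. Palladium-catalysed reductive desulfonylation (Pd(dppp)Cl2 cat., LiBHEt3, THF, 0 °C), with hydride delivered to the less substituted allyl terminus, would come back to the route at 12.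

Further compounds

F1 | step 11 | epoxy alcohol acetate, (10R,11R)-10,11-epoxy-12-hydroxyfarnesyl acetate (2E,6E) | OC[C@@]1(C)O[C@@H]1CC/C(C)=C/CC/C(C)=C/COC(C)=O
F2 | step 11 | epoxy silyl ether acetate, 12-O-tert-butyldimethylsilyl ether of F1 | CC(C)(C)[Si](C)(C)OC[C@@]1(C)O[C@@H]1CC/C(C)=C/CC/C(C)=C/COC(C)=O
F3 | step 11 | bicyclic hydroxy acetate: rings A and B as in 16 with the same ring configuration, CH2OAc (C11) on C9 in place of the furylethyl chain | C=C1CC[C@H]2[C@@](C)(CC[C@@H](O)[C@]2(C)CO[Si](C)(C)C(C)(C)C)[C@@H]1COC(C)=O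
F4 | step 11 | bicyclic diol: F3 with free C11 hydroxyl | C=C1CC[C@H]2[C@@](C)(CC[C@@H](O)[C@]2(C)CO[Si](C)(C)C(C)(C)C)[C@@H]1CO
F5 | step 11 | bicyclic iodide: F4 with iodine in place of the C11 hydroxyl | C=C1CC[C@H]2[C@@](C)(CC[C@@H](O)[C@]2(C)CO[Si](C)(C)C(C)(C)C)[C@@H]1CI
F6 | step 15 | phosphonopropionate ester: 3-O-{2-[bis(2,2,2-trifluoroethoxy)phosphoryl]propanoyl} derivative of 21 (epimers at the phosphorus-bearing carbon) | C=C1CC[C@H]2[C@@](C)(CC[C@@H](OC(=O)C(C)P(=O)(OCC(F)(F)F)OCC(F)(F)F)[C@]2(C)CO[Si](C)(C)C(C)(C)C)[C@@H]1CC/C(=C/CO[Si](C)(C)C(C)(C)C)CO[Si](C)(C)C(C)(C)C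
F7 | step 7 | allylic phenyl sulfone: (2E,6E,10E)-12-(tert-butyldimethylsilyloxy)farnesyl phenyl sulfone | CC(C)(C)[Si](C)(C)OC/C(C)=C/CC/C(C)=C/CC/C(C)=C/CS(=O)(=O)c1ccccc1
F8 | step 7 | furylmethylated sulfone: F7 carrying a furan-3-ylmethyl group on the sulfonyl-bearing carbon (racemic at that carbon) | CC(C)(C)[Si](C)(C)OC/C(C)=C/CC/C(C)=C/CC/C(C)=C/C(Cc1ccoc1)S(=O)(=O)c1ccccc1
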